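The C6 ketone, its α-carbon C7 and the methyl-bearing β-carbon C8 of the 14-membered carbocycle (C1–C14) are read as the product of a Claisen rearrangement. The precursor is not a carbocycle: a 12-membered macrolactone (C6 acyl, C10 oxygen) that already holds the cis-bridging tetrahydrofuran (C1, C14, C13, C12, O; carved from terpinen-4-ol through 1,4-cineole) is methylenated to a 2-methylene oxacycle bearing a (Z)-propenyl group on C10. One [3,3] shift then forges C7–C8, closes the cembrane ring and relays the C10 configuration to C8. Saturation of the transient C9=C10 bond, desilylation and formylation finish the synthesis.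

Key step: step 17

Remark: cembrane numbering (C1 = isopropyl-bearing ether carbon, C12 = methyl-bearing ether carbon, C14 = last ring carbon) is used for all intermediates; commercial (R)-(−)-terpinen-4-ol is assumed to be enantiopure, since it is the only source of the C1 and C12 configurations.

Step 1
Reactants: 1 (R)-(−)-terpinen-4-ol
Product: 3 2-exo-hydroxy-1,4-cineole, via cis-epoxy alcohol 2 (not isolated)
Conditions: t-BuOOH, VO(acac)2 (cat.), CH2Cl2, 0 °C to rt; then TsOH·H2O (cat.), rt
Reagents that add atoms: tert-butyl hydroperoxide, CC(C)(C)OO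
Why: Hydroxyl-directed vanadium-catalysed epoxidation should place the epoxide syn to the tertiary hydroxyl, and acid-catalysed transannular opening of the tertiary epoxide carbon by that hydroxyl should close the 7-oxabicyclo[2.2.1]heptane, so that C1 keeps the configuration of 1 and the bridge forces C12 cis to it.

Step 2
Reactants: 3 2-exo-hydroxy-1,4-cineole
Product: 4 1,4-cineol-2-one
Conditions: Pr4N[RuO4] (cat.), N-methylmorpholine N-oxide, 4 Å molecular sieves, CH2Cl2, rt
Reagents that add atoms: none
Why: Ley–Griffith oxidation of the secondary alcohol should give the bridged ketone; no stereocenter is formed and the C11 carbinol centre is erased on purpose.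

Step 3
Reactants: 4 1,4-cineol-2-one
Product: 5 trimethylsilyl enol ether of 4
Conditions: Me3SiOTf, Et3N, CH2Cl2, 0 °C
Reagents that add atoms: trimethylsilyl trifluoromethanesulfonate, C[Si](C)(C)OS(=O)(=O)C(F)(F)F
Why: Soft enolisation can only go toward C2, because the other α-carbon (C12) is a quaternary bridgehead, so a single silyl enol ether is expected.

Step 4
Reactants: 5 trimethylsilyl enol ether
Product: 6 (1S,12S)-aldehyde acid (cis-2,5-disubstituted tetrahydrofuran; C2 formyl on C1, C11 carboxyl on C12)
Conditions: O3, CH2Cl2/MeOH, −78 °C; Me2S, −78 °C to rt; aqueous work-up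
Reagents that add atoms: ozone, [O-][O+]=O
Why: Ozonolysis of the silyl enol ether should cleave C2–C11 regiospecifically into the C2 aldehyde and the C11 carboxylic acid, leaving both quaternary ether carbons (C1, C12) intact and cis.

Step 5
Reactants: 6 aldehyde acid; 7 triethyl 3-methyl-4-phosphonocrotonate
Product: 8 (2E,4E)-dienoate acid
Conditions: 7, LiN(SiMe3)2 (2.3 equiv), THF/DMPU, −78 to 0 °C; then 6; dilute HCl work-up
Reagents that add atoms: none
Why: Vinylogous Horner–Wadsworth–Emmons olefination of the non-enolisable aldehyde (the carboxylate is a spectator) should give the E,E-dienoate under thermodynamic control, any minor 4Z isomer being removed by chromatography.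

Step 6
Reactants: 8 dienoate acid
Product: 10 Weinreb amide, via acid chloride 9 (not isolated)
Conditions: (COCl)2, DMF (cat.), CH2Cl2, 0 °C; then MeNH(OMe)·HCl, pyridine, 0 °C to rt
Reagents that add atoms: N,O-dimethylhydroxylamine hydrochloride, CNOC.Cl
Why: Acid chloride formation and aminolysis should give the N-methoxy-N-methylamide, so that C11 can be stopped at the aldehyde level in the next step; no stereocenter is involved.

Step 7
Reactants: 10 Weinreb amide
Product: 11 aldehyde dienol
Conditions: i-Bu2AlH (4.5 equiv), CH2Cl2, −78 °C; aqueous potassium sodium tartrate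
Reagents that add atoms: none
Why: One hydride reagent should perform two standard reductions: the dienoate gives the C6 allylic alcohol, and the Weinreb amide, held as its chelated tetrahedral adduct until work-up, gives the C11 aldehyde.

Step 8
Reactants: 11 aldehyde dienol
Product: 12 (11R)-vinyl carbinol
Conditions: Zn(CH=CH2)2 (2.5 equiv, from vinylmagnesium bromide and ZnCl2), 3-exo-(dimethylamino)isoborneol (DAIB, the antipode that directs Re-face attack, 10 mol %), toluene, 0 °C; NH4Cl (aq)
Reagents that add atoms: divinylzinc, C=C[Zn]C=C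
Why: Amino-alcohol-catalysed enantioselective alkenylzinc addition should deliver vinyl to the Re face of the α-quaternary aldehyde under reagent control, setting C11 (R) and installing the vinyl group as a latent C10 aldehyde; the free allylic hydroxyl only consumes zinc reagent.

Step 9
Reactants: 12 vinyl carbinol
Product: 13 (4R,5R)-epoxy alcohol
Conditions: Ti(OiPr)4 (20 mol %), D-(−)-diethyl tartrate (24 mol %), t-BuOOH (1.2 equiv), 4 Å molecular sieves, CH2Cl2, −20 °C
Reagents that add atoms: tert-butyl hydroperoxide, CC(C)(C)OO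
Why: Sharpless asymmetric epoxidation with D-(−)-tartrate should deliver oxygen to the face of the 3,3-disubstituted primary allylic alcohol that sets C4 (reagent control); the hindered secondary vinyl carbinol at C11 reacts far more slowly and the non-allylic C2=C3 bond not at all.

Step 10
Reactants: 13 epoxy alcohol
Product: 14 (4S,11R)-triol
Conditions: NaAlH2(OCH2CH2OMe)2, THF, 0 °C; aqueous potassium sodium tartrate
Reagents that add atoms: none
Why: Intramolecular hydride delivery from the C6 alkoxyaluminate should open the 2,3-epoxy alcohol at C5, giving the 1,3-diol whose tertiary C4 carbinol keeps its C–O bond and so has the configuration of the target.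

Step 11
Reactants: 14 triol
Product: 15 dihydroxy acid
Conditions: TEMPO (cat.), PhI(OAc)2 (2.5 equiv), MeCN/H2O, rt
Reagents that add atoms: water, O
Why: The oxoammonium oxidation should take only the primary alcohol through the aldehyde hydrate to the acid, leaving the tertiary C4 hydroxyl and the hindered secondary C11 hydroxyl.

Step 12
Reactants: 15 dihydroxy acid
Product: 17 bis(triethylsilyl) ether acid, via triethylsilyl ester 16 (not isolated)
Conditions: Et3SiOTf (3.5 equiv), 2,6-lutidine, CH2Cl2, −78 to 0 °C; then THF/pH 5 buffer, rt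
Reagents that add atoms: triethylsilyl trifluoromethanesulfonate, CC[Si](CC)(CC)OS(=O)(=O)C(F)(F)F
Why: The silyl triflate should silylate the tertiary and the hindered secondary hydroxyl in one operation, and the labile silyl ester formed alongside is hydrolysed in the work-up, so both carbinols are masked for lactonisation, methylenation and thermolysis.

Step 13
Reactants: 17 bis(triethylsilyl) ether acid
Product: 18 C10 aldehyde acid
Conditions: OsO4 (cat.), NaIO4 (4 equiv), 2,6-lutidine, dioxane/H2O, rt
Reagents that add atoms: osmium tetroxide, O=[Os](=O)(=O)=O; sodium periodate, [Na+].[O-]I(=O)(=O)=O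
Why: Lemieux–Johnson cleavage should take the monosubstituted vinyl group, which is far more accessible than the C2=C3 bond flanked by two fully substituted carbons, and release the α-silyloxy aldehyde at C10.

Step 14
Reactants: 18 C10 aldehyde acid; 19 (Z)-1-bromoprop-1-ene
Product: 21 (10R,11R)-seco acid, via (Z)-prop-1-enyllithium 20 (not isolated)
Conditions: 19, t-BuLi (2 equiv per 19), Et2O, −78 °C; then 18 (0.4 equiv), THF, −78 °C; NH4Cl (aq) at −78 °C
Reagents that add atoms: none
Why: Bromine–lithium exchange keeps the Z geometry, the first equivalent of 20 deprotonates the acid, and addition to the α-silyloxy aldehyde under non-chelating conditions should follow the polar Felkin–Anh (Cornforth) model to give the 10,11-anti carbinol (10R), which leaves C10–OH as the only free hydroxyl.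

Step 15
Reactants: 21 seco acid
Product: 22 12-membered macrolactone
Conditions: 2-methyl-6-nitrobenzoic anhydride (1.5 equiv), DMAP (3 equiv), CH2Cl2, rt, slow addition of 21 (high dilution)
Reagents that add atoms: none
Why: Shiina macrolactonisation (mixed anhydride, DMAP acyl transfer) should close the lactone on the only free hydroxyl; no stereocenter changes, and the silylated tertiary carbinol cannot form a β-lactone.

Step 16
Reactants: 22 macrolactone
Product: 23 2-methylene oxacycle (exocyclic enol ether C6=C7H2)
Conditions: Cp2TiMe2 (3 equiv), toluene, 70 °C, dark; filtration through basic alumina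
Reagents that add atoms: dimethyltitanocene (Cp2TiMe2), C[Ti](C)(C1C=CC=C1)C1C=CC=C1
Why: Petasis methylenation (ester olefination by thermally generated Cp2Ti=CH2) should convert the lactone carbonyl into the enol ether, with the silyl ethers and both alkenes inert.

Step 17
Reactants: 23 2-methylene oxacycle
Product: 24 14-membered ketone with a 9E double bond
Conditions: toluene, BHT (cat.), base-washed sealed tube, 170 °C
Reagents that add atoms: none
Why: A thermal Claisen ([3,3]-sigmatropic) rearrangement of the allyl vinyl ether C7=C6–O–C10–C9=C8 should break O–C10 and form C7–C8 in one concerted, suprafacial event; the closest known reaction type is the Claisen ring expansion of 2-methylene-6-alkenyl oxacycles made by methylenation of lactones. The carbocycle is closed pericyclically rather than by an exo or endo cyclisation: the one-atom bridge C6–O–C10 of the 12-membered ring is exchanged for the three-carbon bridge C7–C8–C9 (two-atom ring expansion), the tetrahydrofuran is a spectator, and the ester-like s-trans shape of the large ring already holds the exocyclic methylene syn to C10. C8 is set by 1,3-chirality transfer from C10: C7 bonds to the face of C8 from which the C10–O bond departs, and because C7 is an unsubstituted CH2 terminus the outcome is the same for chair and boat arrays, so (10R) with the (Z)-propenyl group gives the C8 configuration of the target (8R in 24, 8S after saturation). The one selectivity needed is that the C11 chain sits outside and not inside the six-atom array (this also makes the new C9=C10 bond E); it is secured by A(1,3) strain between the cis methyl group on C8 and any inside substituent on C10, which forces hydrogen inside. No second [3,3] pathway exists because 23 holds one allyl vinyl ether unit only, and neutral, base-washed conditions guard the enol ether against hydrolysis or ionisation.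

Step 18
Reactants: 24 unsaturated ketone
Product: 25 saturated ketone, bis(triethylsilyl) ether
Conditions: KO2CN=NCO2K, AcOH, pyridine/MeOH, rt (diimide in situ, repeated charges)
Reagents that add atoms: none
Why: Diimide should reduce the 1,2-disubstituted C9=C10 bond but neither the C2=C3 bond, which is shielded by two fully substituted neighbours, nor the ketone; C8 and C11 are untouched.

Step 19
Reactants: 25 saturated ketone
Product: 26 diol (11-O-deformyl target)
Conditions: HF·pyridine, pyridine, THF, 0 °C to rt
Reagents that add atoms: none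
Why: Buffered fluoride should cleave both triethylsilyl ethers without β-elimination or retro-aldol cleavage of the β-hydroxy ketone that is revealed.

Step 20
Reactants: 26 diol
Product: 27 CNP0176107.1 (target)
Conditions: HCO2H/Ac2O (premixed at 50 °C, then cooled), pyridine, CH2Cl2, 0 °C
Reagents that add atoms: formic acid, O=CO
Why: Formylation with the mixed formic acetic anhydride should acylate the secondary C11 hydroxyl, while the tertiary C4 hydroxyl is too hindered to react at 0 °C.

Compound list

1 | (R)-(−)-terpinen-4-ol, (1R)-4-methyl-1-(propan-2-yl)cyclohex-3-en-1-ol | CC(C)[C@]1(O)CC=C(C)CC1 | starting material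
2 | cis-1,2-epoxy-p-menthan-4-ol (epoxide syn to the hydroxyl; from 1) | CC(C)[C@@]1(O)CC[C@]2(C)O[C@@H]2C1 | intermediate
3 | 2-exo-hydroxy-1,4-cineole (1-methyl-4-isopropyl-7-oxabicyclo[2.2.1]heptan-2-exo-ol; bridgeheads as set by 1) | CC(C)[C@]12CC[C@](C)(O1)[C@H](O)C2 | intermediate
4 | 1,4-cineol-2-one (1-methyl-4-isopropyl-7-oxabicyclo[2.2.1]heptan-2-one) | CC(C)[C@]12CC[C@](C)(O1)C(=O)C2 | intermediate
5 | 2-(trimethylsilyloxy)-1,4-cineol-2-ene (silyl enol ether of 4) | CC(C)[C@]12CC[C@](C)(O1)C(O[Si](C)(C)C)=C2 | intermediate
6 | (1S,12S)-aldehyde acid: tetrahydrofuran with isopropyl and formyl (C2) on C1, methyl and carboxyl (C11) on C12, C2 and C11 cis | CC(C)[C@]1(C=O)CC[C@@](C)(C(=O)O)O1 | intermediate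
7 | triethyl 3-methyl-4-phosphonocrotonate, ethyl (E)-4-(diethoxyphosphoryl)-3-methylbut-2-enoate | CCOC(=O)/C=C(/CP(=O)(OCC)OCC)C | starting material
8 | (1S,12S,2E,4E)-dienoate acid (C2–C6 chain as ethyl 3-methylpenta-2,4-dienoate on C1; C11 carboxyl) | CC(C)[C@]1(/C=C/C(C)=C/C(=O)OCC)CC[C@@](C)(C(=O)O)O1 | intermediate
9 | acid chloride of 8 | CC(C)[C@]1(/C=C/C(C)=C/C(=O)OCC)CC[C@@](C)(C(Cl)=O)O1 | intermediate
10 | N-methoxy-N-methylamide of 8 (Weinreb amide at C11) | CC(C)[C@]1(/C=C/C(C)=C/C(=O)OCC)CC[C@@](C)(C(=O)N(C)OC)O1 | intermediate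
11 | aldehyde dienol: C11 aldehyde, (2E,4E)-dienyl C6 primary alcohol | CC(C)[C@]1(/C=C/C(C)=C/CO)CC[C@@](C)(C=O)O1 | intermediate
12 | (1S,11R,12S)-vinyl carbinol: C11 secondary alcohol bearing vinyl, C6 dienol | CC(C)[C@]1(/C=C/C(C)=C/CO)CC[C@@](C)([C@H](O)C=C)O1 | intermediate
13 | (4R,5R)-4,5-epoxide of 12 (2,3-epoxy alcohol, C2=C3 E) | CC(C)[C@]1(/C=C/[C@@]2(C)O[C@@H]2CO)CC[C@@](C)([C@H](O)C=C)O1 | intermediate
14 | (1S,4S,11R,12S)-triol: tertiary C4–OH, primary C6–OH, secondary C11–OH | CC(C)[C@]1(/C=C/[C@@](C)(O)CCO)CC[C@@](C)([C@H](O)C=C)O1 | intermediate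
15 | (1S,4S,11R,12S)-dihydroxy acid (C6 carboxylic acid) | CC(C)[C@]1(/C=C/[C@@](C)(O)CC(=O)O)CC[C@@](C)([C@H](O)C=C)O1 | intermediate
16 | triethylsilyl ester of 17 (tris-silylated 15) | CC(C)[C@]1(/C=C/[C@@](C)(O[Si](CC)(CC)CC)CC(=O)O[Si](CC)(CC)CC)CC[C@@](C)([C@H](O[Si](CC)(CC)CC)C=C)O1 | intermediate
17 | 4,11-bis(triethylsilyl) ether of 15 | CC(C)[C@]1(/C=C/[C@@](C)(O[Si](CC)(CC)CC)CC(=O)O)CC[C@@](C)([C@H](O[Si](CC)(CC)CC)C=C)O1 | intermediate
18 | C10 aldehyde acid (α-silyloxy aldehyde; C11 spatially as in 17) | CC(C)[C@]1(/C=C/[C@@](C)(O[Si](CC)(CC)CC)CC(=O)O)CC[C@@](C)([C@H](O[Si](CC)(CC)CC)C=O)O1 | intermediate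
19 | (Z)-1-bromoprop-1-ene | C/C=C\Br | starting material
20 | (Z)-prop-1-enyllithium | C/C=C\[Li] | intermediate
21 | (1S,4S,10R,11R,12S)-seco acid: free C10–OH bearing (Z)-prop-1-enyl, 10,11-anti, C6 acid | CC(C)[C@]1(/C=C/[C@@](C)(O[Si](CC)(CC)CC)CC(=O)O)CC[C@@](C)([C@H](O[Si](CC)(CC)CC)[C@H](O)/C=C\C)O1 | intermediate
22 | (1S,4S,10R,11R,12S)-12-membered macrolactone (C6 acyl to C10 oxygen, 1,12-oxygen bridge, 2E) | CC(C)[C@]12/C=C/[C@@](C)(O[Si](CC)(CC)CC)CC(=O)O[C@H](/C=C\C)[C@@H](O[Si](CC)(CC)CC)[C@](C)(CC1)O2 | intermediate
23 | 2-methylene oxacycle from 22 (C6=C7H2 exocyclic enol ether) | CC(C)[C@]12/C=C/[C@@](C)(O[Si](CC)(CC)CC)CC(=C)O[C@H](/C=C\C)[C@@H](O[Si](CC)(CC)CC)[C@](C)(CC1)O2 | intermediate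
24 | (1S,4S,8R,11R,12S,2E,9E)-14-membered ketone, 4,11-bis(triethylsilyl) ether (9,10-didehydro-25) | CC(C)[C@]12/C=C/[C@@](C)(O[Si](CC)(CC)CC)CC(=O)C[C@@H](C)/C=C/[C@@H](O[Si](CC)(CC)CC)[C@](C)(CC1)O2 | intermediate
25 | (1S,4S,8S,11R,12S,2E)-ketone, 4,11-bis(triethylsilyl) ether | CC(C)[C@]12/C=C/[C@@](C)(O[Si](CC)(CC)CC)CC(=O)C[C@@H](C)CC[C@@H](O[Si](CC)(CC)CC)[C@](C)(CC1)O2 | intermediate
26 | (1S,4S,8S,11R,12S,2E)-4,11-diol (11-O-deformyl target) | CC(C)[C@]12/C=C/[C@@](C)(O)CC(=O)C[C@@H](C)CC[C@@H](O)[C@](C)(CC1)O2 | intermediate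
27 | CNP0176107.1, (1S,4S,8S,11R,12S,2E)-1,12-epoxy-4-hydroxy-6-oxocembr-2-en-11-yl formate | CC(C)[C@]12/C=C/[C@@](C)(O)CC(=O)C[C@@H](C)CC[C@@H](OC=O)[C@](C)(CC1)O2 | target

Total step count: 20. Longest linear sequence: 20 steps (from 1; 7 and 19 are commercial).

Steps most likely to fail

Step 17. The macrocyclic allyl vinyl ether may not reach the [3,3] array before the acid-labile enol ether is lost, or the C11 chain may sit inside the array and erode the transfer of chirality to C8. The fallback keeps the same bond-forming idea but uses an enolate. It sets out from seco acid 21 and returns at 24. C-Acylation of Meldrum's acid (DCC, DMAP, CH2Cl2) should give the acyl Meldrum's acid F1. Thermolysis of F1 in dilute toluene (90 °C) generates the acylketene, which the C10 hydroxyl traps to give the 14-membered β-keto lactone F2. Its dianion (LiN(i-Pr)2, 2.2 equiv, THF, −78 °C to rt; Carroll rearrangement) should undergo the same suprafacial [3,3] shift, forming C7–C8 and the carbocycle as the β-keto acid F3, which decarboxylates on gentle warming to 24.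

Step 15. Closure of the 12-membered ring onto a hindered secondary allylic hydroxyl may be slow, so that intermolecular esterification or β-elimination of the silyloxy group from the activated acyl intermediate takes over. The fallback activates the alcohol instead of the acid. It sets out from 21 and returns at 22. Dess–Martin oxidation gives the (Z)-enone acid F4. Luche reduction (NaBH4, CeCl3·7H2O, MeOH, −78 °C) under Felkin–Anh control should give the C10 epimer, the (10S)-hydroxy acid F5. An intramolecular Mitsunobu reaction (PPh3, diisopropyl azodicarboxylate, toluene, high dilution) should then close the lactone with inversion at C10 to 22.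

Step 14. Facial selectivity in the addition to the α-silyloxy aldehyde may be poor (polar Felkin–Anh control against the steric demand of the quaternary C12), or the C11 silyl group may migrate to the new alkoxide. The fallback sets C10 by reagent control. It sets out from 18 and returns at 21. Addition of 1-propynylmagnesium bromide (CH3C≡CMgBr, excess, THF, −78 °C) gives the propargylic alcohols F6 as a C10 mixture. Dess–Martin oxidation gives the ynone F7. Noyori asymmetric transfer hydrogenation (RuCl(p-cymene)[TsDPEN], the antipode that gives the 10R carbinol, HCO2H/Et3N) should give the (10R)-propargylic alcohol F8. Lindlar semihydrogenation (H2, Pd/CaCO3 poisoned with Pb(OAc)2, quinoline) then gives the (Z)-allylic alcohol 21.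

Further compounds

F1 | step 17 | acyl Meldrum's acid of 21 (enol form) | CC(C)[C@]1(/C=C/[C@@](C)(O[Si](CC)(CC)CC)CC(O)=C2C(=O)OC(C)(C)OC2=O)CC[C@@](C)([C@H](O[Si](CC)(CC)CC)[C@H](O)/C=C\C)O1
F2 | step 17 | 14-membered β-keto lactone (C6 ketone, C7H2, ester to C10 oxygen) | CC(C)[C@]12/C=C/[C@@](C)(O[Si](CC)(CC)CC)CC(=O)CC(=O)O[C@H](/C=C\C)[C@@H](O[Si](CC)(CC)CC)[C@](C)(CC1)O2
F3 | step 17 | carbocyclic β-keto acid (carboxyl on C7) | CC(C)[C@]12/C=C/[C@@](C)(O[Si](CC)(CC)CC)CC(=O)C(C(=O)O)[C@@H](C)/C=C/[C@@H](O[Si](CC)(CC)CC)[C@](C)(CC1)O2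
F4 | step 15 | (Z)-enone acid (C10 ketone) | CC(C)[C@]1(/C=C/[C@@](C)(O[Si](CC)(CC)CC)CC(=O)O)CC[C@@](C)([C@H](O[Si](CC)(CC)CC)C(=O)/C=C\C)O1
F5 | step 15 | (10S)-hydroxy acid (C10 epimer of 21) | CC(C)[C@]1(/C=C/[C@@](C)(O[Si](CC)(CC)CC)CC(=O)O)CC[C@@](C)([C@H](O[Si](CC)(CC)CC)[C@@H](O)/C=C\C)O1
F6 | step 14 | propargylic alcohols (C10 epimers) | CC(C)[C@]1(/C=C/[C@@](C)(O[Si](CC)(CC)CC)CC(=O)O)CC[C@@](C)([C@H](O[Si](CC)(CC)CC)C(O)C#CC)O1
F7 | step 14 | ynone acid (C10 ketone) | CC(C)[C@]1(/C=C/[C@@](C)(O[Si](CC)(CC)CC)CC(=O)O)CC[C@@](C)([C@H](O[Si](CC)(CC)CC)C(=O)C#CC)O1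
F8 | step 14 | (10R)-propargylic alcohol | CC(C)[C@]1(/C=C/[C@@](C)(O[Si](CC)(CC)CC)CC(=O)O)CC[C@@](C)([C@H](O[Si](CC)(CC)CC)[C@H](O)C#CC)O1
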